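**Assumption:** no reliable catalytic enantioselective version of the cyclobutane-forming step exists for this substrate class, so step 9 sets the three stereocentres relative to one another (racemate) and step 10 secures the absolute configuration by resolution. The target descriptors derived from the given SMILES are S at the cyclobutane CH–aryl, R at the benzylic ring-fusion CH, and S at the ring-fusion CH next to CH2.

## Retrosynthetic overview

1. Target 18 ⇐ racemate 17, resolved on a chiral stationary phase.
2. 17 ⇐ (E)-o-prenyl hydroxystilbene 16 by an intramolecular stepwise (formal) [2+2] of the stilbene C=C with the prenyl C=C; the cyclopentane and cyclobutane rings form together, last.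
3. 16 ⇐ Horner–Wadsworth–Emmons union of chromene aldehyde 8 (ring A plus pyran) with benzylphosphonate 13 (ring B, catechol as bis-TBS ether).
4. 8 ⇐ chromene aldehyde 4 by amino-alkoxide-directed ortho-lithiation and prenylation; 4 ⇐ 3-hydroxy-5-methoxybenzaldehyde 1 by propargyl ether Claisen annulation.
5. Ring order: pyran first, then cyclopentane and cyclobutane in one step.

## Route

**Step 1**
Reactants: 1 3-hydroxy-5-methoxybenzaldehyde
Product: 2 3-methoxy-5-[(2-methylbut-3-yn-2-yl)oxy]benzaldehyde
Conditions: 3-chloro-3-methylbut-1-yne, DBU, CuCl2·2H2O (1 mol%), MeCN, 0 °C → rt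
Reagents that add atoms: 3-chloro-3-methylbut-1-yne, CC(C)(Cl)C#C
Why: Cu-catalysed O-propargylation of a phenol with a tertiary propargylic chloride (via a copper allenylidene) gives the hindered aryl ether, and the aldehyde is inert to DBU.

**Step 2**
Reactants: 2 3-methoxy-5-[(2-methylbut-3-yn-2-yl)oxy]benzaldehyde
Product: 4 7-methoxy-2,2-dimethyl-2H-chromene-5-carbaldehyde, via allenylphenol 3 (not isolated)
Conditions: PhNEt2, 180 °C, 3 h
Reagents that add atoms: none
Why: Aromatic propargyl Claisen rearrangement, then 1,5-H shift and oxa-6π electrocyclisation; the [3,3] shift goes to the ortho carbon next to the formyl group (a meta acceptor directs towards itself, a meta methoxy directs para to itself) and not to the carbon between the two oxygens.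

**Step 3**
Reactants: 4 7-methoxy-2,2-dimethyl-2H-chromene-5-carbaldehyde
Product: 8 7-methoxy-2,2-dimethyl-6-(3-methylbut-2-en-1-yl)-2H-chromene-5-carbaldehyde, via lithium amino alkoxide 5 (not isolated), via ortho-lithiated amino alkoxide 6 (not isolated), via prenylated amino alkoxide 7 (not isolated)
Conditions: Me2NCH2CH2N(Me)Li (from the amine + n-BuLi), THF, −20 °C; n-BuLi (2 equiv), −20 °C; CuBr·SMe2 (cat.), prenyl bromide, −78 °C → rt; aq NH4Cl
Reagents that add atoms: 1-bromo-3-methylbut-2-ene (prenyl bromide), CC(C)=CCBr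
Why: α-Amino alkoxide directed ortho-metalation (Comins protocol), in which the in situ LiO–CH(NR2) group and the OMe group jointly direct lithiation to C6 between them, followed by Cu-mediated SN2 allylation and release of the aldehyde on aqueous work-up.

**Step 4**
Reactants: 9 3,4-dihydroxybenzaldehyde
Product: 10 3,4-bis[(tert-butyldimethylsilyl)oxy]benzaldehyde
Conditions: TBSCl (2.5 equiv), imidazole, DMF, rt
Reagents that add atoms: tert-butyldimethylsilyl chloride, CC(C)(C)[Si](C)(C)Cl
Why: Standard silylation of both phenols gives a catechol protecting group that survives hydride, ZnI2/phosphite and NaH and is removed by fluoride.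

**Step 5**
Reactants: 10 3,4-bis[(tert-butyldimethylsilyl)oxy]benzaldehyde
Product: 11 {3,4-bis[(tert-butyldimethylsilyl)oxy]phenyl}methanol
Conditions: NaBH4, THF–MeOH (4:1), 0 °C
Reagents that add atoms: none
Why: Chemoselective borohydride reduction of the aldehyde leaves the aryl silyl ethers intact at 0 °C.

**Step 6**
Reactants: 11 {3,4-bis[(tert-butyldimethylsilyl)oxy]phenyl}methanol
Product: 13 diethyl {3,4-bis[(tert-butyldimethylsilyl)oxy]benzyl}phosphonate, via benzyltriethoxyphosphonium iodide 12 (not isolated)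
Conditions: ZnI2 (1.5 equiv), P(OEt)3 (3 equiv), toluene, reflux
Reagents that add atoms: triethyl phosphite, CCOP(OCC)OCC
Why: One-flask ZnI2-mediated Michaelis–Arbuzov reaction of an electron-rich benzylic alcohol (P-alkylation of the phosphite, then dealkylation of the phosphonium by iodide) avoids a separate benzylic halide.

**Step 7**
Reactants: 13 diethyl {3,4-bis[(tert-butyldimethylsilyl)oxy]benzyl}phosphonate; 8 7-methoxy-2,2-dimethyl-6-(3-methylbut-2-en-1-yl)-2H-chromene-5-carbaldehyde
Product: 15 (E)-5-{2-[3,4-bis(tert-butyldimethylsilyloxy)phenyl]ethenyl}-7-methoxy-2,2-dimethyl-6-(3-methylbut-2-en-1-yl)-2H-chromene, via sodium phosphonate carbanion 14 (not isolated)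
Conditions: NaH, 15-crown-5 (cat.), THF, 0 °C → rt
Reagents that add atoms: none
Why: Horner–Wadsworth–Emmons olefination of a non-enolisable aldehyde with a benzylic phosphonate gives the (E)-stilbene, and the aryl silyl ethers, prenyl group and chromene tolerate NaH in THF.

**Step 8**
Reactants: 15 (E)-5-{2-[3,4-bis(tert-butyldimethylsilyloxy)phenyl]ethenyl}-7-methoxy-2,2-dimethyl-6-(3-methylbut-2-en-1-yl)-2H-chromene
Product: 16 4-{(E)-2-[7-methoxy-2,2-dimethyl-6-(3-methylbut-2-en-1-yl)-2H-chromen-5-yl]ethenyl}benzene-1,2-diol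
Conditions: TBAF (2.2 equiv), AcOH (2.2 equiv), THF, 0 °C
Reagents that add atoms: none
Why: Fluoride desilylation buffered with acetic acid frees the catechol without forming the air-sensitive catecholate and leaves the chromene and both alkenes untouched.

**Step 9**
Reactants: 16 4-{(E)-2-[7-methoxy-2,2-dimethyl-6-(3-methylbut-2-en-1-yl)-2H-chromen-5-yl]ethenyl}benzene-1,2-diol
Product: 17 racemic cis-fused exo-aryl cyclobutane (1:1 mixture of 18 and its enantiomer)
Conditions: o-xylene, 180 °C (microwave, sealed tube), 20–30 min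
Reagents that add atoms: none
Why: Thermal stepwise (formal) [2+2] cycloaddition of the 4-hydroxystilbene with the ortho prenyl group (5-exo bond from the stilbene carbon next to ring A to the prenyl CH, then 4-exo closure of the CMe2 centre onto the benzylic carbon); the cis ring fusion is the only one the bicyclo[3.2.0] closure allows, the aryl group takes the exo position trans to the neighbouring aryl–C bond, and the product is racemic because the substrate is achiral.

**Step 10**
Reactants: 17 racemic cis-fused exo-aryl cyclobutane (1:1 mixture of 18 and its enantiomer)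
Product: 18 target (cyclobutane CH–aryl S; benzylic ring-fusion CH R; ring-fusion CH next to CH2 S)
Conditions: preparative HPLC on amylose tris(3,5-dimethylphenylcarbamate), hexane/i-PrOH + 0.1% TFA
Reagents that add atoms: none
Why: Chromatographic resolution on a chiral stationary phase makes or breaks no bond; the wanted antipode is collected and its absolute configuration confirmed by ECD against calculation or by X-ray of a heavy-atom derivative.

## Compound list

1 | 3-hydroxy-5-methoxybenzaldehyde | COc1cc(O)cc(C=O)c1 | starting material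
2 | 3-methoxy-5-[(2-methylbut-3-yn-2-yl)oxy]benzaldehyde | COc1cc(OC(C)(C)C#C)cc(C=O)c1 | intermediate
3 | 3-hydroxy-5-methoxy-2-(3-methylbuta-1,2-dien-1-yl)benzaldehyde (allenylphenol, not isolated) | COc1cc(O)c(C=C=C(C)C)c(C=O)c1 | intermediate
4 | 7-methoxy-2,2-dimethyl-2H-chromene-5-carbaldehyde | COc1cc2OC(C)(C)C=Cc2c(C=O)c1 | intermediate
5 | lithium {[2-(dimethylamino)ethyl](methyl)amino}(7-methoxy-2,2-dimethyl-2H-chromen-5-yl)methanolate (racemic at the carbinol carbon, not isolated) | COc1cc2OC(C)(C)C=Cc2c(C(O[Li])N(C)CCN(C)C)c1 | intermediate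
6 | 6-lithio derivative of 5 (not isolated) | COc1cc2OC(C)(C)C=Cc2c(C(O[Li])N(C)CCN(C)C)c1[Li] | intermediate
7 | lithium {[2-(dimethylamino)ethyl](methyl)amino}[7-methoxy-2,2-dimethyl-6-(3-methylbut-2-en-1-yl)-2H-chromen-5-yl]methanolate (not isolated) | COc1cc2OC(C)(C)C=Cc2c(C(O[Li])N(C)CCN(C)C)c1CC=C(C)C | intermediate
8 | 7-methoxy-2,2-dimethyl-6-(3-methylbut-2-en-1-yl)-2H-chromene-5-carbaldehyde | COc1cc2OC(C)(C)C=Cc2c(C=O)c1CC=C(C)C | intermediate
9 | 3,4-dihydroxybenzaldehyde | O=Cc1ccc(O)c(O)c1 | starting material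
10 | 3,4-bis[(tert-butyldimethylsilyl)oxy]benzaldehyde | O=Cc1ccc(O[Si](C)(C)C(C)(C)C)c(O[Si](C)(C)C(C)(C)C)c1 | intermediate
11 | {3,4-bis[(tert-butyldimethylsilyl)oxy]phenyl}methanol | OCc1ccc(O[Si](C)(C)C(C)(C)C)c(O[Si](C)(C)C(C)(C)C)c1 | intermediate
12 | {3,4-bis[(tert-butyldimethylsilyl)oxy]benzyl}triethoxyphosphonium iodide (not isolated) | CCO[P+](OCC)(OCC)Cc1ccc(O[Si](C)(C)C(C)(C)C)c(O[Si](C)(C)C(C)(C)C)c1.[I-] | intermediate
13 | diethyl {3,4-bis[(tert-butyldimethylsilyl)oxy]benzyl}phosphonate | CCOP(=O)(OCC)Cc1ccc(O[Si](C)(C)C(C)(C)C)c(O[Si](C)(C)C(C)(C)C)c1 | intermediate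
14 | sodium salt of the benzylic carbanion of 13 (not isolated) | CCOP(=O)(OCC)[CH-]c1ccc(O[Si](C)(C)C(C)(C)C)c(O[Si](C)(C)C(C)(C)C)c1.[Na+] | intermediate
15 | (E)-5-{2-[3,4-bis(tert-butyldimethylsilyloxy)phenyl]ethenyl}-7-methoxy-2,2-dimethyl-6-(3-methylbut-2-en-1-yl)-2H-chromene | COc1cc2OC(C)(C)C=Cc2c(/C=C/c2ccc(O[Si](C)(C)C(C)(C)C)c(O[Si](C)(C)C(C)(C)C)c2)c1CC=C(C)C | intermediate
16 | 4-{(E)-2-[7-methoxy-2,2-dimethyl-6-(3-methylbut-2-en-1-yl)-2H-chromen-5-yl]ethenyl}benzene-1,2-diol | COc1cc2OC(C)(C)C=Cc2c(/C=C/c2ccc(O)c(O)c2)c1CC=C(C)C | intermediate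
17 | racemate: cis-fused 2,2-dimethylcyclobuta[a]indane annulated with the methoxy-2,2-dimethylchromene, 3,4-dihydroxyphenyl on the cyclobutane CH exo and trans to the adjacent aryl–C bond; 1:1 mixture of 18 and its mirror image | COc1cc2c(c3c1C[C@H]1[C@@H]3[C@H](c3ccc(O)c(O)c3)C1(C)C)C=CC(C)(C)O2.COc1cc2c(c3c1C[C@@H]1[C@H]3[C@@H](c3ccc(O)c(O)c3)C1(C)C)C=CC(C)(C)O2 | intermediate
18 | CNP0207533.1: same constitution and relative configuration as 17, single enantiomer with S at the cyclobutane CH–aryl, R at the benzylic ring-fusion CH, S at the ring-fusion CH next to CH2 | COc1cc2c(c3c1C[C@H]1[C@@H]3[C@H](c3ccc(O)c(O)c3)C1(C)C)C=CC(C)(C)O2 | target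

## Step count and risks

Total step count: 10.
Longest linear sequence: 7 steps (steps 1, 2, 3, 7, 8, 9, 10 from 1; the branch from 9 through steps 4, 5, 6 is equally long).

The three steps most likely to fail:

**Step 3.** Lithiation could go to C8 between the two ring oxygens, or the hindered aryllithium could allylate poorly. The fallback puts the C6 substituent in as a halogen before the pyran ring is made. It sets out from 1: NBS in MeCN at 0 °C brominates para to the free hydroxyl, between CHO and OMe, to give 2-bromo-5-hydroxy-3-methoxybenzaldehyde F1 (separated from the ortho isomer). O-Alkylation as in step 1 gives 2-bromo-3-methoxy-5-[(2-methylbut-3-yn-2-yl)oxy]benzaldehyde F2. Claisen annulation as in step 2 gives 6-bromo-7-methoxy-2,2-dimethyl-2H-chromene-5-carbaldehyde F3. Stille coupling of F3 with tributyl(3-methylbut-2-en-1-yl)stannane (Pd(PPh3)4, CsF, DMF, 90 °C) replaces bromine by prenyl and comes back to the route at 8.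

**Step 9.** The thermal formal [2+2] relies on the free para-hydroxyl of the stilbene and has not been run on this exact ring A; it could stall or give oligomers. The fallback is a photoredox radical-cation [2+2] on the silyl-protected stilbene. It sets out from 15: Ru(bpz)3(PF6)2 (2 mol%), visible light, air, MeNO2 gives the racemic cis-fused exo-aryl bis(tert-butyldimethylsilyl) cyclobutane F4. Desilylation of F4 with TBAF/AcOH comes back to the route at 17.

**Step 2.** The [3,3] shift could go to the carbon between the two oxygens and give the 5-methoxy-7-formyl isomer. The fallback is a boronate-templated ortho-condensation of the phenol with the enal, where the site is chosen by ring nucleophilicity (para to OMe, not para to CHO) instead of by the sigmatropic preference. It sets out from 1: 3-methylbut-2-enal, PhB(OH)2, AcOH, toluene, reflux with a Dean–Stark trap gives the cyclic boronate 7-methoxy-4-(2-methylprop-1-en-1-yl)-2-phenyl-4H-1,3,2-benzodioxaborinine-5-carbaldehyde F5. On further heating F5 loses phenylboronic acid to an o-quinone methide that closes by oxa-6π electrocyclisation and comes back to the route at 4.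

## Further compounds

F1 | step 3 | 2-bromo-5-hydroxy-3-methoxybenzaldehyde | COc1cc(O)cc(C=O)c1Br
F2 | step 3 | 2-bromo-3-methoxy-5-[(2-methylbut-3-yn-2-yl)oxy]benzaldehyde | COc1cc(OC(C)(C)C#C)cc(C=O)c1Br
F3 | step 3 | 6-bromo-7-methoxy-2,2-dimethyl-2H-chromene-5-carbaldehyde | COc1cc2OC(C)(C)C=Cc2c(C=O)c1Br
F4 | step 9 | racemic bis(tert-butyldimethylsilyl) ether of 17 (1:1 mixture of both enantiomers) | COc1cc2c(c3c1C[C@H]1[C@@H]3[C@H](c3ccc(O[Si](C)(C)C(C)(C)C)c(O[Si](C)(C)C(C)(C)C)c3)C1(C)C)C=CC(C)(C)O2.COc1cc2c(c3c1C[C@@H]1[C@H]3[C@@H](c3ccc(O[Si](C)(C)C(C)(C)C)c(O[Si](C)(C)C(C)(C)C)c3)C1(C)C)C=CC(C)(C)O2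
F5 | step 2 | 7-methoxy-4-(2-methylprop-1-en-1-yl)-2-phenyl-4H-1,3,2-benzodioxaborinine-5-carbaldehyde (racemic at C4) | COc1cc2OB(c3ccccc3)OC(C=C(C)C)c2c(C=O)c1
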